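**Plan**
1. The last cuts remove the five O-protecting groups and break the CH2–CH2 bond of the C5 side chain. That bond is traced back to the Cα=Cβ bond of an enone made by Wittig olefination of a 5-formyl-2,3-dihydrobenzofuran.
2. Enabling feature: ring A (C3a, C4, C5, C6, C7, C7a) bears only O1 on C7a, C3 on C3a and the chain on C5 (para to O1), and C4, C6 and C7 are CH. Ring A is therefore cut at C3a–C4 and C5–C6 into a ring-B-fused 4-oxy-2-pyranone (C3a, C7a, C7, C6) and propiolaldehyde (C4, C5, formyl carbon).
3. Ring B is cut at C3–C3a (Knoevenagel condensation) and at C2–C3 and C2–O1 (formal [4+1] annulation with a benzylic sulfonium ylide).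
4. Forward order: the pyranone ring is bought, ring B is closed on it, and ring A is grown out of the pyranone with loss of CO2. The chain is then joined, followed by hydrogenation and deacetylation.
5. Stereochemistry: C2 comes from an enantiopure isothiocineole benzylide (reagent control, closure with inversion) and C3 follows as the trans partner. All later steps are run neutral so that neither centre is touched.

Key step: step 6

Assumption: the facial bias of the isothiocineole benzylide is taken to be the one that governs its additions to aldehydes and imines (aryl group syn to the sulfur lone pair, attack on the ylide face turned away from the gem-dimethyl carbon), which maps the (1R,4R,5R) sulfide onto (2S); should the first experiment show the opposite sense, the (1S,4S,5S) sulfide from (S)-limonene is used with nothing else changed.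

Step 1
Reactants: 1 2,4-dihydroxyacetophenone
Product: 2 2,4-bis(benzyloxy)acetophenone
Conditions: BnBr (2.4 equiv), K2CO3, DMF, 70 °C
Reagents that add atoms: benzyl bromide, BrCc1ccccc1
Why: Williamson ether synthesis: carbonate in warm DMF alkylates both phenols, the hydrogen-bonded 2-OH included, and benzyl ethers withstand the oxidations, ylides and heating to come yet leave at the end under neutral hydrogenolysis.

Step 2
Reactants: 2 2,4-bis(benzyloxy)acetophenone
Product: 3 2-[2,4-bis(benzyloxy)phenyl]-2-oxoacetaldehyde (the arylglyoxal)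
Conditions: SeO2 (1.3 equiv), 1,4-dioxane/H2O, reflux; hydrate dried by azeotrope with toluene
Reagents that add atoms: selenium dioxide, O=[Se]=O
Why: Riley oxidation: SeO2 attacks the enol of the aryl methyl ketone and turns CH3 into CHO, a standard route to arylglyoxals that alkoxyaryl ketones and benzyl ethers tolerate.

Step 3
Reactants: 4 4-(bromomethyl)phenyl acetate; 5 (1R,4R,5R)-4,7,7-trimethyl-6-thiabicyclo[3.2.1]octane (isothiocineole)
Product: 6 (1R,4R,5R,6R)-6-[4-(acetyloxy)benzyl]-4,7,7-trimethyl-6-thiabicyclo[3.2.1]octan-6-ium trifluoromethanesulfonate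
Conditions: CF3SO3Li (5 equiv), CH2Cl2/H2O, rt
Reagents that add atoms: lithium trifluoromethanesulfonate, [Li+].[O-]S(=O)(=O)C(F)(F)F
Why: SN2 S-alkylation of the sulfide by the benzylic bromide, made irreversible by exchange of bromide for the non-nucleophilic sulfonate; only the exo lone pair of the bicyclic sulfide is open, so sulfur should become a single (R) stereocentre.

Step 4
Reactants: 3 2-[2,4-bis(benzyloxy)phenyl]-2-oxoacetaldehyde; 6 the sulfonium trifluoromethanesulfonate; 7 4-hydroxy-2H-pyran-2-one
Product: 11 4-[(2S,3S)-3-[2,4-bis(benzyloxy)benzoyl]-4-oxo-2,3-dihydro-4H-furo[3,2-c]pyran-2-yl]phenyl acetate (trans), via alkylidene pyrandione 8 (not isolated), via sulfonium benzylide 9 (not isolated), via betaine 10 (not isolated)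
Conditions: (a) 3 + 7, ethylenediammonium diacetate (5 mol %), 4 Å MS, THF/CH2Cl2, 0 °C to rt; (b) 6, LiN(SiMe3)2 (1.0 equiv), THF, −78 °C; (c) 9 into 8 by cannula, −78 to −20 °C, then AcOH
Reagents that add atoms: none
Why: Proposed new method: Knoevenagel condensation of the acidic C3–H of 7 with the aldehyde of 3 gives the doubly activated alkylidene 8, whose exocyclic carbon takes up the preformed benzylide 9 irreversibly (the enolate of 10 is far too stabilised to expel the ylide again), and the C4 enolate oxygen, rather than the lactone carbonyl oxygen, then displaces the sulfide in a 5-exo-tet SN2 closure with inversion; C2 is set by the sulfonium auxiliary (one ylide conformer, one open face) and C3 follows as the trans partner, which is both the product of the less crowded anti betaine and the thermodynamic isomer, while inverse addition of exactly one equivalent of ylide leaves no base that could start beta-elimination of O1; the closest known reactions are the formal [4+1] annulation of alpha-ylidene 1,3-dicarbonyl compounds with chiral camphor-derived allylic sulfonium ylides and the epoxidation and aziridination of aldehydes and imines with isothiocineole benzylides, whereas a chiral benzylide on a glyoxal-derived alkylidene pyrandione has not been shown.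

Step 5
Reactants: 12 propargyl alcohol
Product: 13 propiolaldehyde (kept as a toluene solution)
Conditions: activated MnO2 (12 equiv), toluene, rt; filtered through Celite, dried over MgSO4, assayed and used the same day
Reagents that add atoms: none
Why: Oxidation of a propargylic alcohol on activated MnO2 stops at the aldehyde, and working in toluene gives the volatile, polymerisable ynal as a solution that goes straight into the next step.

Step 6
Reactants: 11 the (2S,3S)-dihydrofuro[3,2-c]pyran-4-one; 13 propiolaldehyde
Product: 15 4-[(2S,3S)-3-[2,4-bis(benzyloxy)benzoyl]-5-formyl-2,3-dihydro-1-benzofuran-2-yl]phenyl acetate, via bridged lactone 14 (not isolated)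
Conditions: 13 (5 equiv, two portions), BHT (5 mol %), toluene, silanised sealed tube, 125 °C
Reagents that add atoms: none
Why: The 2-pyranone diene of 11 (C3a=C7a–C7=C6 in benzofuran numbering) adds across the triple bond of 13 in a thermal normal-demand [4+2] cycloaddition to give the bridged lactone 14, which at this temperature loses CO2 at once by retro-[4+2] reaction and becomes the benzene ring. The closest known reaction type is the Diels–Alder/decarboxylation sequence of 2-pyranones, 4-alkoxy-2-pyranones included, with propiolates, ynones and acetylenedicarboxylates to give substituted benzenes. Ring A closes by an intermolecular [4+2] cycloaddition (bonds C3a–C4 and C5–C6, four ring atoms from the pyranone and two from the alkyne) and is aromatised by the cycloreversion. No stereocentre is created: the two bridgehead centres of 14 vanish with CO2, so the face of attack is irrelevant, and C2 and C3 are spectators. The step needs regioselectivity (formyl on C5, not C4), secured because the ring B oxygen on C7a and the lactone oxygen on C6 together put the largest HOMO coefficient on C3a, which therefore bonds to the electrophilic terminal carbon of the ynal, and because the fully substituted C3a can only accommodate the CH terminus. It also needs C2 and C3 to survive the heating: neutral silanised glass avoids enolisation and beta-elimination at C3, and the acetoxy group keeps the C2 aryl ring too electron-poor for ionisation of the benzylic C2–O1 bond.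

Step 7
Reactants: 2 2,4-bis(benzyloxy)acetophenone
Product: 16 1-[2,4-bis(benzyloxy)phenyl]-2-bromoethanone
Conditions: CuBr2 (2.1 equiv), EtOAc/CHCl3 1:1, reflux
Reagents that add atoms: copper dibromide, [Cu+2].[Br-].[Br-]
Why: Heterogeneous alpha-bromination of an aryl methyl ketone with CuBr2 runs through the copper-bound enol and therefore spares the electron-rich ring and stops at the monobromide.

Step 8
Reactants: 16 1-[2,4-bis(benzyloxy)phenyl]-2-bromoethanone
Product: 18 1-[2,4-bis(benzyloxy)phenyl]-2-(triphenyl-λ5-phosphanylidene)ethanone, via phosphonium bromide 17 (not isolated)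
Conditions: PPh3, toluene, rt to 50 °C; then CH2Cl2, aq NaOH (1 M), rt
Reagents that add atoms: triphenylphosphine, c1ccc(cc1)P(c1ccccc1)c1ccccc1
Why: SN2 quaternisation of PPh3 by the phenacyl bromide followed by deprotonation of the acidic phosphonium salt with aqueous base is the standard preparation of a stabilised acyl phosphorane.

Step 9
Reactants: 15 the 5-formyl-dihydrobenzofuran; 18 the acyl phosphorane
Product: 19 4-[(2S,3S)-3-[2,4-bis(benzyloxy)benzoyl]-5-[(E)-3-[2,4-bis(benzyloxy)phenyl]-3-oxoprop-1-en-1-yl]-2,3-dihydro-1-benzofuran-2-yl]phenyl acetate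
Conditions: 18 (1.5 equiv), toluene, 100 °C
Reagents that add atoms: none
Why: Wittig olefination of an aromatic aldehyde with a stabilised acyl ylide gives the (E)-enone, and the ylide is far too weak a base to remove C3–H, so ring B and both stereocentres stay intact.

Step 10
Reactants: 19 the tetrabenzyl enone
Product: 20 4-[(2S,3S)-3-(2,4-dihydroxybenzoyl)-5-[3-(2,4-dihydroxyphenyl)-3-oxopropyl]-2,3-dihydro-1-benzofuran-2-yl]phenyl acetate
Conditions: H2 (1 atm), Pd/C (10 wt % Pd), EtOAc/EtOH 1:1, rt, stopped as soon as debenzylation is complete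
Reagents that add atoms: none
Why: Heterogeneous catalytic hydrogenation saturates the enone C=C and hydrogenolyses the four primary benzyl aryl ethers under neutral conditions, while the ring-held secondary C2–O1 bond next to the electron-poor acetoxyphenyl group and the electron-rich aryl ketones should react far more slowly.

Step 11
Reactants: 20 the monoacetate
Product: 21 1-(2,4-dihydroxyphenyl)-3-[(2S,3S)-3-(2,4-dihydroxybenzoyl)-2-(4-hydroxyphenyl)-2,3-dihydro-1-benzofuran-5-yl]propan-1-one (CNP0136359.1)
Conditions: NH4OAc (8 equiv), MeOH/H2O 4:1, rt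
Reagents that add atoms: none
Why: Neutral ammonium acetate-promoted solvolysis of a phenyl acetate releases the last phenol without building up phenoxide, so neither quinone-methide opening of C2–O1 nor beta-elimination at C3 can start and the (2S,3S) configuration is kept.

**Compound list**
1 | 2,4-dihydroxyacetophenone | CC(=O)c1ccc(O)cc1O | starting material
2 | 2,4-bis(benzyloxy)acetophenone | CC(=O)c1ccc(OCc2ccccc2)cc1OCc1ccccc1 | intermediate
3 | 2-[2,4-bis(benzyloxy)phenyl]-2-oxoacetaldehyde | O=CC(=O)c1ccc(OCc2ccccc2)cc1OCc1ccccc1 | intermediate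
4 | 4-(bromomethyl)phenyl acetate | CC(=O)Oc1ccc(CBr)cc1 | starting material
5 | (1R,4R,5R)-4,7,7-trimethyl-6-thiabicyclo[3.2.1]octane (isothiocineole) | C[C@@H]1CC[C@@H]2C[C@H]1SC2(C)C | starting material
6 | (1R,4R,5R,6R)-6-[4-(acetyloxy)benzyl]-4,7,7-trimethyl-6-thiabicyclo[3.2.1]octan-6-ium trifluoromethanesulfonate | C[C@@H]1CC[C@@H]2C[C@H]1[S@@+](Cc1ccc(OC(C)=O)cc1)C2(C)C.[O-]S(=O)(=O)C(F)(F)F | intermediate
7 | 4-hydroxy-2H-pyran-2-one | O=c1cc(O)cco1 | starting material
8 | 3-[2-[2,4-bis(benzyloxy)phenyl]-2-oxoethylidene]-2H-pyran-2,4(3H)-dione (not isolated; alkene geometry not defined) | O=C1OC=CC(=O)C1=CC(=O)c1ccc(OCc2ccccc2)cc1OCc1ccccc1 | intermediate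
9 | sulfonium benzylide of 6, carbanion on the benzylic carbon (not isolated) | C[C@@H]1CC[C@@H]2C[C@H]1[S@@+]([CH-]c1ccc(OC(C)=O)cc1)C2(C)C | intermediate
10 | betaine: 4-oxido-2-pyranon-3-yl carbon (future C3, aroyl-bearing) bonded to the sulfonium-bearing benzylic carbon (future C2) (not isolated) | O=C1OC=CC([O-])=C1[C@H](C(=O)c1ccc(OCc2ccccc2)cc1OCc1ccccc1)[C@H](c1ccc(OC(C)=O)cc1)[S@@+]1[C@@H]2C[C@@H](CC[C@H]2C)C1(C)C | intermediate
11 | 4-[(2S,3S)-3-[2,4-bis(benzyloxy)benzoyl]-4-oxo-2,3-dihydro-4H-furo[3,2-c]pyran-2-yl]phenyl acetate | O=C1OC=CC2=C1[C@H](C(=O)c1ccc(OCc3ccccc3)cc1OCc1ccccc1)[C@@H](c1ccc(OC(C)=O)cc1)O2 | intermediate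
12 | propargyl alcohol | C#CCO | starting material
13 | propiolaldehyde | C#CC=O | intermediate
14 | bridged lactone, a 2-oxabicyclo[2.2.2]octa-5,7-dien-3-one whose quaternary bridgehead is the future C3a and whose O-bearing bridgehead is the future C6, formyl on the new C=C next to the latter; (2S,3S) in ring B, bridgeheads from either face (not isolated) | O=C1OC2C=C3O[C@H](c4ccc(OC(C)=O)cc4)[C@@H](C(=O)c4ccc(OCc5ccccc5)cc4OCc4ccccc4)C13C=C2C=O | intermediate
15 | 4-[(2S,3S)-3-[2,4-bis(benzyloxy)benzoyl]-5-formyl-2,3-dihydro-1-benzofuran-2-yl]phenyl acetate | O=Cc1ccc2c(c1)[C@H](C(=O)c1ccc(OCc3ccccc3)cc1OCc1ccccc1)[C@@H](c1ccc(OC(C)=O)cc1)O2 | intermediate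
16 | 1-[2,4-bis(benzyloxy)phenyl]-2-bromoethanone | O=C(CBr)c1ccc(OCc2ccccc2)cc1OCc1ccccc1 | intermediate
17 | [2-[2,4-bis(benzyloxy)phenyl]-2-oxoethyl]triphenylphosphonium bromide (not isolated) | O=C(C[P+](c1ccccc1)(c1ccccc1)c1ccccc1)c1ccc(OCc2ccccc2)cc1OCc1ccccc1.[Br-] | intermediate
18 | 1-[2,4-bis(benzyloxy)phenyl]-2-(triphenyl-λ5-phosphanylidene)ethanone | O=C(C=P(c1ccccc1)(c1ccccc1)c1ccccc1)c1ccc(OCc2ccccc2)cc1OCc1ccccc1 | intermediate
19 | 4-[(2S,3S)-3-[2,4-bis(benzyloxy)benzoyl]-5-[(E)-3-[2,4-bis(benzyloxy)phenyl]-3-oxoprop-1-en-1-yl]-2,3-dihydro-1-benzofuran-2-yl]phenyl acetate | O=C(/C=C/c1ccc2c(c1)[C@H](C(=O)c1ccc(OCc3ccccc3)cc1OCc1ccccc1)[C@@H](c1ccc(OC(C)=O)cc1)O2)c1ccc(OCc2ccccc2)cc1OCc1ccccc1 | intermediate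
20 | 4-[(2S,3S)-3-(2,4-dihydroxybenzoyl)-5-[3-(2,4-dihydroxyphenyl)-3-oxopropyl]-2,3-dihydro-1-benzofuran-2-yl]phenyl acetate | O=C(CCc1ccc2c(c1)[C@H](C(=O)c1ccc(O)cc1O)[C@@H](c1ccc(OC(C)=O)cc1)O2)c1ccc(O)cc1O | intermediate
21 | 1-(2,4-dihydroxyphenyl)-3-[(2S,3S)-3-(2,4-dihydroxybenzoyl)-2-(4-hydroxyphenyl)-2,3-dihydro-1-benzofuran-5-yl]propan-1-one (CNP0136359.1) | O=C(CCc1ccc2c(c1)[C@H](C(=O)c1ccc(O)cc1O)[C@@H](c1ccc(O)cc1)O2)c1ccc(O)cc1O | target

Total step count: 11.
Longest linear sequence: 7 steps (1, 2, 4, 6, 9, 10, 11).

**Steps most likely to fail**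

Step 4.
- The alkylidene may be drained by Michael addition of unreacted hydroxypyranone, or by self-cycloaddition, before the ylide arrives.
- Leftover glyoxal may divert the ylide into epoxidation.
- The facial bias of the ylide may not carry over to a Michael acceptor.
- Any surviving base may start beta-elimination of O1 from C2 and erode the enantiomeric purity.

The fallback uses known chemistry, sets out from 2 and 7 and returns at 11. Claisen–Schmidt condensation of 2 with 4-hydroxybenzaldehyde (KOH, EtOH) should give the 4-hydroxychalcone F1. Acetylation (Ac2O, pyridine) should give the 4-acetoxychalcone F2. Oxidative radical [3+2] annulation of 7 onto F2 follows, with Mn(OAc)3·2H2O in AcOH at 80 °C. Here trivalent manganese oxidises the 1,3-dicarbonyl unit to its C3 radical, which adds to the alpha carbon of the enone, and the benzylic radical is oxidised and captured by the C4 oxygen. This should give the racemic trans product, that is 11 together with its (2R,3R) enantiomer F3. Preparative chromatography on an immobilised amylose carbamate phase then delivers 11.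

Step 6.
- The cycloaddition may be too slow at a temperature at which the ynal polymerises.
- Prolonged heating may cause enolisation at C3 with reversible opening of the C2–O1 bond and loss of enantiomeric purity.

The fallback sets out from 11 and returns at 15. The alkyne is replaced by an alkene that carries its own leaving group. 2-Bromoacrolein has the same polarisation, so its CH2 terminus bonds to C3a and its formyl-bearing carbon to C6. It should add at 70–80 °C in toluene, with propylene oxide present as a neutral acid scavenger, to give the bridged bromo lactone F4. Gentle further warming should expel CO2 to give the 5-bromo-4,5-dihydrobenzofuran-5-carbaldehyde F5, which aromatises by loss of HBr to 15.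

Step 10.
- The benzylic C2–O1 bond may be hydrogenolysed, or the aryl ketones over-reduced, while the hindered ortho benzyl ethers are still being cleaved.

The fallback sets out from 19 and returns at 20 and separates the two tasks without hydrogen gas. Conjugate reduction of the enone with [(Ph3P)CuH]6 in wet toluene should give the tetrabenzyl dihydrochalcone F6. Lewis-acid debenzylation with BCl3 and pentamethylbenzene in CH2Cl2 at −78 °C then removes the four benzyl groups as a Friedel–Crafts adduct. The C2–O1 bond is shielded from ionisation by the acetoxy group and by the neighbouring acyl-bearing carbon. The product is 20.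

**Further compounds**
F1 | step 4 | (E)-1-[2,4-bis(benzyloxy)phenyl]-3-(4-hydroxyphenyl)prop-2-en-1-one | O=C(/C=C/c1ccc(O)cc1)c1ccc(OCc2ccccc2)cc1OCc1ccccc1
F2 | step 4 | 4-[(E)-3-[2,4-bis(benzyloxy)phenyl]-3-oxoprop-1-en-1-yl]phenyl acetate | CC(=O)Oc1ccc(/C=C/C(=O)c2ccc(OCc3ccccc3)cc2OCc2ccccc2)cc1
F3 | step 4 | 4-[(2R,3R)-3-[2,4-bis(benzyloxy)benzoyl]-4-oxo-2,3-dihydro-4H-furo[3,2-c]pyran-2-yl]phenyl acetate (enantiomer of 11) | O=C1OC=CC2=C1[C@@H](C(=O)c1ccc(OCc3ccccc3)cc1OCc1ccccc1)[C@H](c1ccc(OC(C)=O)cc1)O2
F4 | step 6 | bridged bromo lactone, 2-oxabicyclo[2.2.2]oct-5-en-3-one adduct of 11 and 2-bromoacrolein, (2S,3S) in ring B, new centres not defined | O=C1OC2C=C3O[C@H](c4ccc(OC(C)=O)cc4)[C@@H](C(=O)c4ccc(OCc5ccccc5)cc4OCc4ccccc4)C13CC2(Br)C=O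
F5 | step 6 | 4-[(2S,3S)-3-[2,4-bis(benzyloxy)benzoyl]-5-bromo-5-formyl-2,3,4,5-tetrahydro-1-benzofuran-2-yl]phenyl acetate, C5 not defined | O=CC1(Br)C=CC2=C(C1)[C@H](C(=O)c1ccc(OCc3ccccc3)cc1OCc1ccccc1)[C@@H](c1ccc(OC(C)=O)cc1)O2
F6 | step 10 | 4-[(2S,3S)-3-[2,4-bis(benzyloxy)benzoyl]-5-[3-[2,4-bis(benzyloxy)phenyl]-3-oxopropyl]-2,3-dihydro-1-benzofuran-2-yl]phenyl acetate | O=C(CCc1ccc2c(c1)[C@H](C(=O)c1ccc(OCc3ccccc3)cc1OCc1ccccc1)[C@@H](c1ccc(OC(C)=O)cc1)O2)c1ccc(OCc2ccccc2)cc1OCc1ccccc1
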